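**Strategy.** Daucane numbering: C1 quaternary fusion carbon, C4 carbinol, C5 fusion CH, C6 and C10 acyloxy carbons; ring A cyclopentane, ring B cycloheptene. Everything rests on the C4–C5 bond of ring A. The key step exploits the aldol retron C4(OH)–C5–C6(O), whose O4 and C6 are cis on ring A. A nucleophile-catalysed aldol-lactonisation of an acyclic keto acid forms C4–C5 and O4–C6 in one operation. It closes ring A and a temporary β-lactone and sets C4 and C5 from C1. The precursor is the unzipped form of a Diels–Alder-derived p-menthene carrying C1 and C10. Ring B follows by ring-closing metathesis.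

Key step: step 7

Assumption: carbon labels C1–C15 are those of the target and are kept for the same atoms in every intermediate; the facial sense of step 2 is taken from the formyl C–H···O binding model for 2-substituted acroleins, and the mirror-image catalyst is equally available.

Step 1
Reactants: 1 3-methylbut-1-yne; 2 ethylene
Product: 3 2-isopropylbuta-1,3-diene
Conditions: RuCl2(=CHPh)(PCy3)(H2IMes) (second-generation Grubbs catalyst, 3 mol %), 2 (4 atm), CH2Cl2, rt; distil
Reagents that add atoms: none
Why: Cross enyne metathesis of a terminal alkyne and ethylene should give the 2-substituted 1,3-diene with every atom of both partners retained and without any stereocentre.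

Step 2
Reactants: 3 2-isopropylbuta-1,3-diene; 4 methacrolein
Product: 5 (1S)-1-methyl-4-(propan-2-yl)cyclohex-3-ene-1-carbaldehyde
Conditions: (S)-3,3-diphenyl-1-(2-methylphenyl)tetrahydro-1H,3H-pyrrolo[1,2-c][1,3,2]oxazaborole (10 mol %), HN(SO2CF3)2 (9 mol %), CH2Cl2, −78 °C
Reagents that add atoms: none
Why: Enantioselective Diels–Alder reaction under chiral oxazaborolidinium catalysis, in which the 2-alkyl diene should add with para orientation to s-trans methacrolein bound through B–O coordination and a formyl C–H···O contact while a phenyl group of the catalyst screens one face, so that the quaternary C1 is set as S by the catalyst.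

Step 3
Reactants: 5 (1S)-1-methyl-4-(propan-2-yl)cyclohex-3-ene-1-carbaldehyde; 6 vinylmagnesium bromide
Product: 8 (1R)-1-[(1S)-1-methyl-4-(propan-2-yl)cyclohex-3-en-1-yl]prop-2-en-1-ol, via divinylzinc 7 (not isolated)
Conditions: 6, ZnCl2, Et2O, 0 °C, then 1,4-dioxane, filter; (+)-MIB [(2R)-3-exo-morpholinoisoborneol] (10 mol %), 5, toluene, 0 °C; H2O
Reagents that add atoms: none
Why: Amino-alcohol-catalysed asymmetric addition of an alkenylzinc reagent to an aldehyde, in which the zinc chelate of (+)-MIB should deliver the vinyl group to the Re face of the non-enolisable aldehyde and set C10 as R by reagent control, the substrate itself having almost no facial bias.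

Step 4
Reactants: 8 (1R)-1-[(1S)-1-methyl-4-(propan-2-yl)cyclohex-3-en-1-yl]prop-2-en-1-ol
Product: 9 tert-butyldimethylsilyl ether of 8
Conditions: TBSOTf, 2,6-lutidine, CH2Cl2, 0 °C
Reagents that add atoms: tert-butyldimethylsilyl triflate, CC(C)(C)[Si](C)(C)OS(=O)(=O)C(F)(F)F
Why: Silylation of a hindered secondary alcohol by a silyl triflate masks O10, which would otherwise lactonise onto the activated C6 acid in step 7, and leaves both stereocentres untouched.

Step 5
Reactants: 9 tert-butyldimethylsilyl ether of 8
Product: 11 (3S)-3-[(1R)-1-(tert-butyldimethylsilyloxy)prop-2-en-1-yl]-3,7-dimethyl-6-oxooctanal, via secondary ozonide 10 (not isolated)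
Conditions: O3 (1 equiv), CH2Cl2, −78 °C; PPh3, −78 °C to rt
Reagents that add atoms: ozone, [O-][O+]=O
Why: Chemoselective ozonolysis followed by reductive work-up, in which electrophilic ozone should prefer the electron-rich trisubstituted ring alkene over the vinyl group that is deactivated by the allylic silyloxy group and screened by C1, so that the six-membered ring is unzipped into the C4 isopropyl ketone and the C6 aldehyde.

Step 6
Reactants: 11 (3S)-3-[(1R)-1-(tert-butyldimethylsilyloxy)prop-2-en-1-yl]-3,7-dimethyl-6-oxooctanal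
Product: 12 (3S)-3-[(1R)-1-(tert-butyldimethylsilyloxy)prop-2-en-1-yl]-3,7-dimethyl-6-oxooctanoic acid
Conditions: NaClO2, NaH2PO4, 2-methylbut-2-ene, t-BuOH–H2O, rt
Reagents that add atoms: sodium chlorite, [Na+].[O-]Cl=O
Why: Pinnick oxidation raises the C6 aldehyde to the acid under buffered conditions that spare ketone, silyl ether and vinyl group, the alkene scavenger removing hypochlorous acid.

Step 7
Reactants: 12 (3S)-3-[(1R)-1-(tert-butyldimethylsilyloxy)prop-2-en-1-yl]-3,7-dimethyl-6-oxooctanoic acid
Product: 15 (1R,2S,5R)-2-[(1R)-1-(tert-butyldimethylsilyloxy)prop-2-en-1-yl]-2-methyl-5-(propan-2-yl)-6-oxabicyclo[3.2.0]heptan-7-one, via tosyl mixed anhydride 13 (not isolated), via acylpyridinium enolate 14 (not isolated)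
Conditions: TsCl, 4-pyrrolidinopyridine (1 equiv), iPr2NEt, CH2Cl2, rt, slow addition of 12
Reagents that add atoms: none
Why: TsCl turns acid 12 into mixed anhydride 13, 4-pyrrolidinopyridine takes over the acyl group, iPr2NEt removes the acidified C5–H to give (Z)-acylpyridinium enolate 14, C5 adds to the C4 ketone and the new C4 alkoxide attacks C6 and expels the pyridine. The closest known reaction type is the nucleophile-catalysed aldol-lactonisation of keto acids, which is established for cyclopentane-fused β-lactones with a tertiary carbinol carbon. Ring A closes by a 5-(enolexo)-exo-trig aldol addition and the temporary β-lactone by a 4-exo-trig acyl substitution. C5 is controlled by C1: with the C1–C2 tether perpendicular to the enolate plane, A1,3 strain places the methyl group inside and the bulky silyloxyallyl group outside, so that C6 ends up cis to the methyl group and trans to C10. C4 is controlled by the lactonisation, since only the aldolate with O4 cis to C6 can close while the other one reverts by retro-aldol, which makes the step self-correcting. The step needs enolisation at the acid terminus next to a more acidic ketone, which acylpyridinium activation secures, and closure onto a hindered isopropyl ketone, which the geminal substitution at C1 and the irreversible lactonisation favour.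

Step 8
Reactants: 15 bicyclic β-lactone
Product: 16 (1R,2S,3S)-3-[(1R)-1-(tert-butyldimethylsilyloxy)prop-2-en-1-yl]-2-(hydroxymethyl)-3-methyl-1-(propan-2-yl)cyclopentan-1-ol
Conditions: LiAlH4, Et2O, 0 °C; H2O
Reagents that add atoms: none
Why: Hydride reduction of the strained β-lactone by acyl–oxygen cleavage should release the tertiary C4 alcohol and the primary C6 alcohol without touching C4, C5 or the silyl ether.

Step 9
Reactants: 16 cyclopentane diol
Product: 17 (1R,2R,5S)-5-[(1R)-1-(tert-butyldimethylsilyloxy)prop-2-en-1-yl]-2-hydroxy-5-methyl-2-(propan-2-yl)cyclopentane-1-carbaldehyde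
Conditions: TEMPO (10 mol %), PhI(OAc)2, CH2Cl2, rt
Reagents that add atoms: none
Why: Oxoammonium-catalysed (TEMPO) oxidation takes only the primary alcohol, since the C4 alcohol is tertiary, and its near-neutral medium should avoid epimerisation at C5, retro-aldol cleavage and loss of water.

Step 10
Reactants: 17 β-hydroxy aldehyde; 18 tributyl(2-methylprop-2-en-1-yl)stannane
Product: 19 (1R,2S,3S)-3-[(1R)-1-(tert-butyldimethylsilyloxy)prop-2-en-1-yl]-2-[(1S)-1-hydroxy-3-methylbut-3-en-1-yl]-3-methyl-1-(propan-2-yl)cyclopentan-1-ol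
Conditions: MgBr2·OEt2, CH2Cl2, −78 to −20 °C; H2O
Reagents that add atoms: none
Why: Chelation-controlled Lewis-acid-mediated allylstannane addition, in which MgBr2 ties O4 and the aldehyde oxygen into a six-membered chelate whose face toward C1 is blocked by the cis methyl group, so that the methallyl group should enter from the open face and set C6 as S.

Step 11
Reactants: 19 homoallylic diol; 20 3,4-dimethoxybenzoyl chloride
Product: 21 (1S)-1-{(1S,2R,5S)-5-[(1R)-1-(tert-butyldimethylsilyloxy)prop-2-en-1-yl]-2-hydroxy-5-methyl-2-(propan-2-yl)cyclopentyl}-3-methylbut-3-en-1-yl 3,4-dimethoxybenzoate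
Conditions: DMAP, Et3N, CH2Cl2, rt to 40 °C
Reagents that add atoms: none
Why: DMAP-catalysed acylation by an acid chloride should esterify the secondary C6 alcohol only, the tertiary C4 alcohol being too hindered, with retention at C6.

Step 12
Reactants: 21 silylated veratrate
Product: 22 (1S)-1-{(1S,2R,5S)-2-hydroxy-5-[(1R)-1-hydroxyprop-2-en-1-yl]-5-methyl-2-(propan-2-yl)cyclopentyl}-3-methylbut-3-en-1-yl 3,4-dimethoxybenzoate
Conditions: HF·pyridine, THF, 0 °C to rt
Reagents that add atoms: none
Why: Fluoride-induced desilylation in a mildly acidic medium should free the C10 alcohol without acyl migration or ester cleavage.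

Step 13
Reactants: 22 diene diol
Product: 23 (3R,3aS,4S,8R,8aS)-3,8-dihydroxy-6,8a-dimethyl-3-(propan-2-yl)-1,2,3,3a,4,5,8,8a-octahydroazulen-4-yl 3,4-dimethoxybenzoate
Conditions: RuCl2(=CHPh)(PCy3)(H2IMes) (second-generation Grubbs catalyst, 10 mol %), CH2Cl2 (2 mM), reflux
Reagents that add atoms: none
Why: Ring-closing metathesis, in which the catalyst should load on the vinyl carbinol, aided by its free hydroxyl group, and close onto the 1,1-disubstituted alkene to give ring B with the trisubstituted C8=C9 bond, the trans arms on ring A translating into the trans ring fusion.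

Step 14
Reactants: 23 bicyclic diol monoester; 24 angelic acid
Product: 26 CNP0142353.1, via angelic trichlorobenzoic anhydride 25 (not isolated)
Conditions: 24, 2,4,6-trichlorobenzoyl chloride, Et3N, toluene, rt; then 23, 80 °C
Reagents that add atoms: none
Why: Yamaguchi-type mixed-anhydride esterification run without a nucleophilic catalyst should acylate the secondary allylic C10 alcohol with retention at C10 and without Z-to-E isomerisation of the angeloyl group, the tertiary C4 alcohol staying free.

**Compound list**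

1 | 3-methylbut-1-yne | C#CC(C)C | starting material
2 | ethylene | C=C | starting material
3 | 2-isopropylbuta-1,3-diene | C=CC(=C)C(C)C | intermediate
4 | methacrolein | C=C(C)C=O | starting material
5 | (1S)-1-methyl-4-(propan-2-yl)cyclohex-3-ene-1-carbaldehyde | O=C[C@]1(C)CC=C(C(C)C)CC1 | intermediate
6 | vinylmagnesium bromide | C=C[Mg]Br | starting material
7 | divinylzinc | C=C[Zn]C=C | intermediate
8 | (1R)-1-[(1S)-1-methyl-4-(propan-2-yl)cyclohex-3-en-1-yl]prop-2-en-1-ol | C=C[C@@H](O)[C@]1(C)CC=C(C(C)C)CC1 | intermediate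
9 | tert-butyldimethylsilyl ether of 8 | C=C[C@@H](O[Si](C)(C)C(C)(C)C)[C@]1(C)CC=C(C(C)C)CC1 | intermediate
10 | secondary ozonide of 9 (6,7,8-trioxabicyclo[3.2.1]octane bridging C4 and C6, bridgehead configuration open) | C=C[C@@H](O[Si](C)(C)C(C)(C)C)[C@@]1(C)CCC2(C(C)C)OOC(C1)O2 | intermediate
11 | (3S)-3-[(1R)-1-(tert-butyldimethylsilyloxy)prop-2-en-1-yl]-3,7-dimethyl-6-oxooctanal | C=C[C@@H](O[Si](C)(C)C(C)(C)C)[C@](C)(CC=O)CCC(=O)C(C)C | intermediate
12 | (3S)-3-[(1R)-1-(tert-butyldimethylsilyloxy)prop-2-en-1-yl]-3,7-dimethyl-6-oxooctanoic acid | C=C[C@@H](O[Si](C)(C)C(C)(C)C)[C@](C)(CC(=O)O)CCC(=O)C(C)C | intermediate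
13 | mixed anhydride of 12 and 4-methylbenzenesulfonic acid | C=C[C@@H](O[Si](C)(C)C(C)(C)C)[C@](C)(CC(=O)OS(=O)(=O)c1ccc(C)cc1)CCC(=O)C(C)C | intermediate
14 | zwitterionic (Z)-enolate of the 1-acyl-4-(pyrrolidin-1-yl)pyridinium derived from 12 | C=C[C@@H](O[Si](C)(C)C(C)(C)C)[C@](C)(/C=C(\[O-])[n+]1ccc(N2CCCC2)cc1)CCC(=O)C(C)C | intermediate
15 | (1R,2S,5R)-2-[(1R)-1-(tert-butyldimethylsilyloxy)prop-2-en-1-yl]-2-methyl-5-(propan-2-yl)-6-oxabicyclo[3.2.0]heptan-7-one (cis-fused β-lactone on the face of the C1 methyl group) | C=C[C@@H](O[Si](C)(C)C(C)(C)C)[C@@]1(C)CC[C@]2(C(C)C)OC(=O)[C@H]12 | intermediate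
16 | (1R,2S,3S)-3-[(1R)-1-(tert-butyldimethylsilyloxy)prop-2-en-1-yl]-2-(hydroxymethyl)-3-methyl-1-(propan-2-yl)cyclopentan-1-ol | C=C[C@@H](O[Si](C)(C)C(C)(C)C)[C@@]1(C)CC[C@@](O)(C(C)C)[C@@H]1CO | intermediate
17 | (1R,2R,5S)-5-[(1R)-1-(tert-butyldimethylsilyloxy)prop-2-en-1-yl]-2-hydroxy-5-methyl-2-(propan-2-yl)cyclopentane-1-carbaldehyde | C=C[C@@H](O[Si](C)(C)C(C)(C)C)[C@@]1(C)CC[C@@](O)(C(C)C)[C@@H]1C=O | intermediate
18 | tributyl(2-methylprop-2-en-1-yl)stannane | C=C(C)C[Sn](CCCC)(CCCC)CCCC | starting material
19 | (1R,2S,3S)-3-[(1R)-1-(tert-butyldimethylsilyloxy)prop-2-en-1-yl]-2-[(1S)-1-hydroxy-3-methylbut-3-en-1-yl]-3-methyl-1-(propan-2-yl)cyclopentan-1-ol | C=C[C@@H](O[Si](C)(C)C(C)(C)C)[C@@]1(C)CC[C@@](O)(C(C)C)[C@@H]1[C@@H](O)CC(C)=C | intermediate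
20 | 3,4-dimethoxybenzoyl chloride (veratroyl chloride) | COc1ccc(cc1OC)C(=O)Cl | starting material
21 | (1S)-1-{(1S,2R,5S)-5-[(1R)-1-(tert-butyldimethylsilyloxy)prop-2-en-1-yl]-2-hydroxy-5-methyl-2-(propan-2-yl)cyclopentyl}-3-methylbut-3-en-1-yl 3,4-dimethoxybenzoate | C=C[C@@H](O[Si](C)(C)C(C)(C)C)[C@@]1(C)CC[C@@](O)(C(C)C)[C@@H]1[C@@H](OC(=O)c2ccc(OC)c(OC)c2)CC(C)=C | intermediate
22 | (1S)-1-{(1S,2R,5S)-2-hydroxy-5-[(1R)-1-hydroxyprop-2-en-1-yl]-5-methyl-2-(propan-2-yl)cyclopentyl}-3-methylbut-3-en-1-yl 3,4-dimethoxybenzoate | C=C[C@@H](O)[C@@]1(C)CC[C@@](O)(C(C)C)[C@@H]1[C@@H](OC(=O)c2ccc(OC)c(OC)c2)CC(C)=C | intermediate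
23 | (3R,3aS,4S,8R,8aS)-3,8-dihydroxy-6,8a-dimethyl-3-(propan-2-yl)-1,2,3,3a,4,5,8,8a-octahydroazulen-4-yl 3,4-dimethoxybenzoate | O[C@@H]1C=C(C)C[C@H](OC(=O)c2ccc(OC)c(OC)c2)[C@@H]2[C@]1(C)CC[C@@]2(O)C(C)C | intermediate
24 | angelic acid, (2Z)-2-methylbut-2-enoic acid | C/C=C(/C)C(=O)O | starting material
25 | (2Z)-2-methylbut-2-enoic 2,4,6-trichlorobenzoic anhydride | C/C=C(/C)C(=O)OC(=O)c1c(Cl)cc(Cl)cc1Cl | intermediate
26 | CNP0142353.1, (3R,3aS,4S,8R,8aS)-3-hydroxy-6,8a-dimethyl-8-{[(2Z)-2-methylbut-2-enoyl]oxy}-3-(propan-2-yl)-1,2,3,3a,4,5,8,8a-octahydroazulen-4-yl 3,4-dimethoxybenzoate | C/C=C(/C)C(=O)O[C@@H]1C=C(C)C[C@H](OC(=O)c2ccc(OC)c(OC)c2)[C@@H]2[C@]1(C)CC[C@@]2(O)C(C)C | target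

Total step count: 14. Longest linear sequence: 14 steps.

**Steps most likely to fail**

**Step 7.**
- What may go wrong: the aldol addition onto the hindered isopropyl ketone may be slow. The activated acid could then drift into self-condensation, or facial selectivity at C5 could erode.
- Fallback: it sets out from keto aldehyde 11 and returns at hydroxy aldehyde 17. Enamine catalysis (pyrrolidine and AcOH, 20 mol % each, CH2Cl2, 0 °C) should enolise only the aldehyde terminus and close ring A by a 5-enolexo aldol addition onto the C4 ketone.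
- Stereochemistry: reversible addition and epimerisation at C5 should funnel the isomers toward 17. In 17, C6 is trans to both the silyloxyallyl and the isopropyl group and is hydrogen-bonded to O4.
- Why it is held in reserve: although shorter, nothing traps the aldol there, so loss of water to the conjugated enal can take over.

**Step 3.**
- What may go wrong: reagent control on the neopentyl aldehyde may be incomplete, because a background addition promoted by residual magnesium salts can compete.
- Fallback: it sets out from 5 and returns at 8. Uncatalysed addition of 6 (THF, −78 °C) gives the C10-epimeric allylic alcohols F1, and Dess–Martin oxidation gives the vinyl ketone F2.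
- Return to the route: Corey–Bakshi–Shibata reduction should then give 8, using (S)-1-methyl-3,3-diphenyltetrahydro-1H,3H-pyrrolo[1,2-c][1,3,2]oxazaborole and catecholborane in toluene at −78 °C. The tertiary alkyl group acts as the large substituent.
- What changes: C10 is set by hydride delivery instead of carbon delivery, and both epimers of F1 are used.

**Step 14.**
- What may go wrong: acylation of the neopentyl allylic alcohol may be sluggish, and prolonged heating may isomerise the angeloyl unit to the E isomer.
- Fallback: it sets out from 23 and ends at 26. Esterification with 2-[bis(2,2,2-trifluoroethoxy)phosphoryl]propanoic acid (DCC, DMAP, CH2Cl2) gives the phosphonopropionate ester F3.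
- Return to the route: Still–Gennari olefination (KHMDS, 18-crown-6, THF, −78 °C, then acetaldehyde) builds the Z-alkene on the ester already in place.

**Further compounds**

F0 | step 7 | none | none
F1 | step 3 | 1-[(1S)-1-methyl-4-(propan-2-yl)cyclohex-3-en-1-yl]prop-2-en-1-ol as both C10 epimers | C=CC(O)[C@]1(C)CC=C(C(C)C)CC1
F2 | step 3 | 1-[(1S)-1-methyl-4-(propan-2-yl)cyclohex-3-en-1-yl]prop-2-en-1-one | C=CC(=O)[C@]1(C)CC=C(C(C)C)CC1
F3 | step 14 | C10 2-[bis(2,2,2-trifluoroethoxy)phosphoryl]propanoate of 23 (phosphonate α-carbon as both epimers) | CC(C(=O)O[C@@H]1C=C(C)C[C@H](OC(=O)c2ccc(OC)c(OC)c2)[C@@H]2[C@]1(C)CC[C@@]2(O)C(C)C)P(=O)(OCC(F)(F)F)OCC(F)(F)F
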